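At one constant temperature, time is what I read a flask by, so I turned the target readings into a clock.

| flask | starting material | coupling partner | free catalyst | time |
|---|---|---|---|---|
| south-east | 0.300 M | 0.450 M | 0.0150 M |  |
| north | 0.900 M | 0.450 M | 0.0150 M |  |
| north-east | 0.300 M | 0.680 M | 0.0150 M |  |
| west | 0.300 M | 0.450 M | 0.00750 M |  |
| south | 0.300 M | 0.450 M | 0.0150 M | 78 min |

| run | time / min | [target] / M |
|---|---|---|
| south-east run | 0.52 | 0.0084 |
| south-east run | 0.99 | 0.0146 |
| south-east run | 1.9 | 0.0223 |
| south-east run | 3.6 | 0.0397 |
| south-east run | 6.8 | 0.0730 |
| south-east run | 13 | 0.1193 |
| north run | 0.52 | 0.0194 |
| north run | 0.99 | 0.0413 |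
| north run | 1.9 | 0.0696 |
| north run | 3.6 | 0.1154 |
| north run | 6.8 | 0.1918 |
| north run | 13 | 0.2933 |
| north-east run | 0.52 | 0.0079 |
| north-east run | 0.99 | 0.0150 |
| north-east run | 1.9 | 0.0307 |
| north-east run | 3.6 | 0.0548 |
| north-east run | 6.8 | 0.0905 |
| north-east run | 13 | 0.1457 |
| west run | 0.52 | 0 |
| west run | 0.99 | 0 |
| west run | 1.9 | 0 |
| west run | 3.6 | 0.0024 |
| west run | 6.8 | 0.0031 |
| west run | 13 | 0.0031 |

(each reading ± 0.002 M)

- the power of [coupling partner] that the first rate follows, about the charge of the south-east run; measure it at two percent of starting material made into target
- the power of [starting material] that the first rate follows, about the charge of the south-east run; measure it at two percent of starting material made into target (one fixed amount of target, the same in the runs compared)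
- target in the south run at 78 min, as a share of the starting material charged

- Overall: starting material + coupling partner -> target, with free catalyst as catalyst.
- Constant volume, constant temperature.
- What is held in complexes is read along with the free species.
- An order is taken over about fifteen percent of the charge, up and down.

The south flask carries the charge of the south-east flask, so I reckoned it from the south-east run. Starting material is the limiting reagent there, 0.300 M against 0.450 M of coupling partner.

In the first instants, the south-east flask made 0.0084 M of target by 0.52 min, so turnover began at once. The west flask, with 0.00750 M of free catalyst against 0.0150 M, read 0 M at 1.9 min and stood at 0.0031 M at both 6.8 min and 13 min. Its catalyst charge was half, yet the south-east reading at 13 min was 38.5 times the west reading, a ratio that carries the scatter of both. So I did not scale by catalyst, and I took the pace from the south-east run itself.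

At 3.6 min, tripled starting material in the north flask gave 2.91 times the south-east target, a power of 0.971. The north-east readings at 3.6 min and 6.8 min, summed against the south-east ones, gave a power of 0.615 for coupling partner. Both are readings, with their scatter.

For the middle of the run I defined the clock as the logarithm of starting material charged over starting material remaining, divided by time, an apparent first-order constant. At 13 min in the south-east run it read 0.0390 /min, with 39.8 % turned. At 6.8 min it had read 0.0410 /min, so the pace had barely moved.

Toward the end, coupling partner falls to 0.150 M at full turnover, a third of its charge. With my power, that slows the clock by a factor of 0.509.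

So I set two marks on a scale. Power zero in coupling partner keeps the clock constant and gives 95.2 % at 78 min. Power one, the plain second-order law calibrated on the same reading, has a constant of 0.102 /M/min and gives 87.3 %. Placing my power between the marks, I committed to 90.4 %. This assumes the catalyst keeps its pace beyond 13 min, where the readings end.

The forecast gave a power of 0.6 (0.2 to 1) for coupling partner, a power of 1 (0.75 to 1.25) for starting material and 85 % (65 % to 94 %) for the share, lower than mine, shaded for “possible slow deactivation or product inhibition”.

The south flask gave 89.9 % at 78 min, and the first rate followed a power of 0.66 in coupling partner and 1.0 in starting material.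

    2 free catalyst ⇌ catalyst dimer, settled at all times (1300 /M)
    catalyst dimer + starting material + coupling partner → target + catalyst dimer (66.00 /M²/min)
    free catalyst + impurity → spent catalyst
    2 coupling partner ⇌ idle reagent dimer, settled at all times (2.980 /M)

The impurity stood at 0.00697 M in the south flask, against 0.0150 M of free catalyst charged. Averaged over the south run, the clock ran at 0.0294 /min, slower than the 0.0390 /min read in the south-east run at 13 min. Scaled by my power to the north-east charge, the clock gives a half-time of 13.8 min. In the north-east flask, the target made came to half of the charge at 13.4 min.

(The earlier runs and the new flask stem from a simulated flask on assumed constants.)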